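all flasks: Q 0.25 M; D 1.2 mol%
- gamma: E 0.34 equiv; run made earlier
- alpha: E 0.75 equiv; run made earlier
- flask: E 0.500 equiv; time 50 min

- gamma (time / min: J / %): 12.0: 25.6; 15.0: 31.1; 20.0: 40.2; 25.0: 48.6; 30.0: 55.4; 40.0: 68.2
- alpha (time / min: J / %): 12.0: 22.9; 15.0: 28.1; 20.0: 36.9; 25.0: 44.7; 30.0: 52.0; 40.0: 64.5

(scatter of a reading: 0.3 percentage points)



- time, not beyond 50 min, at which the flask holds most J
- the amount of J, in percent of the Q charged, at that time

Early on, at 12.0 min, the gamma run held 25.6% of J and the alpha run 22.9%, so the run with less E led. Could E still cap J, which D makes from Q? By 40.0 min J in gamma stood at twice the charge of E, so one E per Q was excluded. How much did E matter? Raising it by a factor of 2.21 changed J at that time by a factor of 1.06, so I interpolated this flask to 66.8%.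

Was J still rising at the limit? Taking Q as the concentration that set the order, I read a late pseudo-first-order constant from the last two readings of each run and interpolated it to 0.0324 min⁻¹. That gave me 76.0% at 50 min, still rising, with the best time at the limit. This flask's limit stood at 50.0 min on a catalyst clock, the time multiplied by the loading of D and divided by the 1.2 mol% of both runs. I assumed a rate first order in D, which the two runs, made at one loading, did not test.

The forecast gave 50 min and 77%, above mine: “J should therefore still be rising at the time limit”.

The flask gave 76.5% at 50.0 min.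

    G → D + J (k = 0.0951 s⁻¹)
    Q + D ⇌ G (K = 2.48 L mol⁻¹, k = 10.9 L mol⁻¹ s⁻¹)
    E + D ⇌ L (K = 3.50 L mol⁻¹, k = 1.51 L mol⁻¹ s⁻¹)
    L → D + X (k = 0.172 s⁻¹)

On the catalyst clock this flask ended at 50.0 min. The neighbour flask, the same charge with 0.72 mol% of D, stopped after 50 min at 30.0 min on that clock. That sent me to the 30.0 min readings, 55.4% in gamma and 52.0% in alpha, which interpolate to 54.1% at 0.500 equiv of E. The neighbour flask held 54.4% of J.

(The readings come from a simulation for an exercise, noise included.)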